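## The problem

The target (compound 19) is a diaryl ketone. Ring A (2-ethyl-4,6-dihydroxyphenyl) and ring B (a phenol) share one carbonyl carbon, and ring B carries on its other ortho carbon a CH2 group that ends at C6 of a 4-hydroxy-2H-pyran-2-one. Both aryl carbons on the ketone have two ortho substituents (ethyl and hydroxyl on ring A, hydroxyl and CH2 on ring B). The carbonyl is therefore shielded on all four sides, and making either aryl–carbonyl bond by Friedel–Crafts acylation or by adding an aryl metal to a hindered acyl partner is the operation most likely to fail. Ring B is also 1,2,3-trisubstituted, a pattern that electrophilic substitution of a phenol does not deliver. The molecule has no stereocentre, so nothing has to be set or relayed; the difficulties are regiochemical and steric.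

Several groups need gentle handling. The pyrone is a vinylogous acid and a lactone, in effect a masked 3,5-diketo acid whose open form carries a nucleophilic carbon placed to attack the diaryl ketone. The three phenols are electron-rich and acidic. The CH2 between ring B and the pyrone is doubly activated. The pyrone is therefore best closed late under neutral conditions, with the phenols carried as methyl ethers that fall together at the end.

The feature that opens the route is the substitution of ring B: aroyl on C1, hydroxyl on C2, CH2 on C6, and hydrogen on C3 to C5. This is an ortho-acylphenol, so C1 to C3 can come from a 1,3-diketone that already contains the ring A ketone, and C4 to C6 from a β-keto acetal that carries the acetic ester arm on its ketone carbon.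

## Retrosynthesis

**19 from 18.** The three aryl O–CH3 bonds of 19 are cut last, which leads back to the trimethyl ether 18. Methyl ethers are chosen over benzyl or silyl ethers because they survive every Lewis acid, base and heating step before them. The forward reaction must cleave one ether para and two ethers ortho to the ketone without harming the pyrone.

**18 from 16.** The lactone O1–C2 bond of the pyrone in 18 is cut to give the keto-dioxinone 16, by way of the acylketene 17. Closure by thermal cycloreversion and enol trapping is preferred to base-mediated lactonisation of an open 3,5-diketo ester, because a base would also enolise the chain toward the diaryl ketone. Compound 16 holds the whole carbon skeleton in a form that is stable to storage.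

**16 from 12 and 13.** The C–C bond between the side-chain ketone and the dioxinone CH2 of 16 is cut. This gives the arylacetic acid 12, activated in the flask as imidazolide 14, and the commercial dioxinone 13, used as its lithium dienolate 15. The pyrone thus arrives as one four-carbon block. The forward acylation must be faster than proton transfer from the acidic benzylic CH2 of 14.

**12 from 10 via 11.** Acid 12 comes from ester 11 by hydrolysis, and 11 from phenol 10 by O-methylation. These two adjustments are the price of bringing the side chain in at the correct oxidation level and of masking the one phenol that the ring synthesis leaves free.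

**10 from 7 and 8 (key cut).** Ring B of 10 is cut at C3–C4 and C1–C6. This gives the bis(silyl enol ether) 7 of the ring A 1,3-diketone and the keto acetal 8; the open-chain adduct 9 lies between them. Cutting here, and not at the aryl–carbonyl bond, means the congested ketone carbon is already bonded to ring A before ring B exists. Both precursors are open-chain and carry no ring B at all. The forward reaction must join the terminal carbon of 7 to the acetal carbon of 8 and the central carbon of 7 to the ketone carbon of 8, in that sense only.

**7 from 4 via 5.** The two O–Si bonds of 7 are cut in turn, through the mono-silyl enol ether 5 and its lithium dienolate 6, back to the diketone 4. Stepwise silylation is the established way to convert a 1,3-diketone into its dianion equivalent.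

**4 from 1.** The C2–C3 bond of the diketone 4 is cut to give the methyl ketone 2 and ethyl acetate 3 (Claisen condensation). The aryl–acetyl bond of 2 is then cut to give 1-ethyl-3,5-dimethoxybenzene 1 (Friedel–Crafts acetylation). This is the only aryl–carbonyl bond made in the route, and it is made with the smallest possible acyl group.

## Roads not taken

**Alternative 1:** Ring B would be cut at C1–C2 and C5–C6. The forward step is a Diels–Alder addition of diene A2 (1-methoxycyclohexa-1,3-diene) to ynone A1, 5-(tert-butyldimethylsilyloxy)-1-(2-ethyl-4,6-dimethoxyphenyl)pent-2-yn-1-one. The bicyclo[2.2.2]octadiene then expels its two-carbon bridge on heating (Alder–Rickert) and leaves ring B as A3, {2-[2-(tert-butyldimethylsilyloxy)ethyl]-6-methoxyphenyl}(2-ethyl-4,6-dimethoxyphenyl)methanone.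

- Merits: the donor–acceptor pairing of A2 and A1 fixes the regiochemistry without ambiguity. The ring B oxygen arrives already methylated, and the ketone is again in place before ring B is made.
- Weak points: A1 needs about three steps from 1, one of them an acetylide addition next to the di-ortho-substituted ring. A2 is normally obtained mixed with its unconjugated isomer and is used in excess. The cycloreversion needs strong heating. The side chain of A3 is two oxidation levels too low, so desilylation and oxidation must follow before acid 12 is reached.
- Comparison: the length to 12 is about the same as in the chosen plan. In regiochemical certainty this road is the better one. The chosen plan sets against it a ring-forming step at −78 to 20 °C, a side chain delivered at the ester level and no redox adjustment.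

**Alternative 2:** Ring A would be made late from an open chain. The β-keto ester A4, methyl 3-{2-[2-(tert-butyldimethylsilyloxy)ethyl]-6-methoxyphenyl}-3-oxopropanoate, adds to enone A5, (E)-hex-3-en-2-one. The methyl ketone enolate then acylates on the ester and closes A6, racemic trans-4-{2-[2-(tert-butyldimethylsilyloxy)ethyl]-6-methoxybenzoyl}-5-ethylcyclohexane-1,3-dione, which is dehydrogenated to the resorcinol.

- Merits: the ring A substitution pattern is unambiguous, with no Friedel–Crafts regiochemistry to trust. The ring A hydroxyls appear free, so only one methyl ether would remain to be cleaved.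
- Weak points: A4 already contains the 1,2,3-trisubstituted ring B, so the hard ring is left to be bought or built by several directed-metalation steps. The Michael addition joins a hindered keto ester to a β-substituted enone. Two stereocentres are made only to be destroyed. The oxidative aromatisation of a triketone must spare a silyl ether, and the free resorcinol then has to be carried or re-protected through the pyrone assembly.
- Comparison: this road is longer and builds the easy ring. Its one real advantage is the milder end-game deprotection. The chosen plan pays for its global demethylation but constructs the congested ring directly.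

**Alternative 3:** Ring B would be bought as an aryne, and its C1–C(=O) and C6–CH2 bonds formed at once. The aryne released by fluoride from A7, 3-methoxy-2-(trimethylsilyl)phenyl trifluoromethanesulfonate, inserts into the C(acyl)–CH2 bond of the ring A β-keto ester A8, methyl 3-(2-ethyl-4,6-dimethoxyphenyl)-3-oxopropanoate. The product is A9, methyl 2-[2-(2-ethyl-4,6-dimethoxybenzoyl)-3-methoxyphenyl]acetate, which is the same compound as 11.

- Merits: A9 would be reached in three steps from 1 (acetylation, methoxycarbonylation, insertion) against six in the chosen plan. The methoxy group is already in place, and the regiochemistry of addition to the methoxy aryne is reliable.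
- Weak points: after the enolate carbon has added to the aryne, the aryl anion next to the methoxy group must attack a ketone that sits on the 2,6-disubstituted ring A. The tetra-ortho-substituted aryl–carbonyl bond is therefore made in this very step, between two hindered centres. If that addition is slow, protonation gives plain α-arylation without insertion, and excess aryne arylates again. A7 is costly.
- Comparison: if the insertion tolerated this ketone, this would be the shorter and better road, and that is said plainly. The chosen plan sets against its three extra steps that none of its bonds is formed at a carbonyl flanked by two di-ortho-substituted rings.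

Key step: step 5

Assumption: compounds 1, 8 and 13 are taken as purchasable; the silyl enol ether double bonds are written Z, as expected from the chelated enol, and this geometry has no bearing on the outcome because the bond ends in the aromatic ring.

## Route

Step 1
Reactants: 1 1-ethyl-3,5-dimethoxybenzene
Product: 2 1-(2-ethyl-4,6-dimethoxyphenyl)ethan-1-one
Conditions: AcCl, AlCl3, CH2Cl2, −10 → 0 °C
Reagents that add atoms: acetyl chloride, CC(=O)Cl
Why: Friedel–Crafts acylation; the two equivalent positions next to the ethyl group are each para to one methoxy group and ortho to the other and should be preferred over the position between the two methoxy groups, as in acylations of 3,5-dialkoxytoluenes. Low temperature and about one equivalent of AlCl3 should limit cleavage of the ortho methyl ether.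

Step 2
Reactants: 2 1-(2-ethyl-4,6-dimethoxyphenyl)ethan-1-one, 3 ethyl acetate
Product: 4 1-(2-ethyl-4,6-dimethoxyphenyl)butane-1,3-dione
Conditions: NaH, EtOAc, THF, 66 °C; then aq. HCl
Reagents that add atoms: none
Why: Claisen condensation of the methyl ketone enolate with the ester, driven by formation of the sodium diketonate; the hindered aryl ketone offers no second enolisable or electrophilic site.

Step 3
Reactants: 4 1-(2-ethyl-4,6-dimethoxyphenyl)butane-1,3-dione
Product: 5 (Z)-1-(2-ethyl-4,6-dimethoxyphenyl)-3-(trimethylsilyloxy)but-2-en-1-one
Conditions: TMSCl, NEt3, toluene, 20 °C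
Reagents that add atoms: chlorotrimethylsilane, C[Si](C)(C)Cl
Why: O-silylation of the enolised 1,3-diketone under soft enolisation, the standard first stage of bis(silyl enol ether) synthesis; silylation at the less hindered acetyl oxygen is expected, and the other regioisomer would converge on the same diene in step 4.

Step 4
Reactants: 5 (Z)-1-(2-ethyl-4,6-dimethoxyphenyl)-3-(trimethylsilyloxy)but-2-en-1-one
Product: 7 (Z)-1-(2-ethyl-4,6-dimethoxyphenyl)-1,3-bis(trimethylsilyloxy)buta-1,3-diene, via lithium dienolate 6 (not isolated)
Conditions: LiN(i-Pr)2, THF, −78 °C; then TMSCl, −78 → 20 °C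
Reagents that add atoms: chlorotrimethylsilane, C[Si](C)(C)Cl
Why: Kinetic deprotonation of the methyl group of the β-silyloxy enone and O-silylation of the dienolate, the established second stage for 1,3-diketone-derived 1,3-bis(silyloxy)buta-1,3-dienes. The moisture-sensitive diene should be freed from LiCl by filtration in pentane and used crude.

Step 5
Reactants: 7 (Z)-1-(2-ethyl-4,6-dimethoxyphenyl)-1,3-bis(trimethylsilyloxy)buta-1,3-diene, 8 methyl 5,5-dimethoxy-3-oxopentanoate
Product: 10 methyl 2-[2-(2-ethyl-4,6-dimethoxybenzoyl)-3-hydroxyphenyl]acetate, via open-chain keto ester adduct 9 (not isolated)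
Conditions: TiCl4, CH2Cl2, −78 → 20 °C; then aq. NaHCO3
Reagents that add atoms: none
Why: Formal (3+3) cyclocondensation of a 1,3-bis(silyloxy)buta-1,3-diene with a β-keto acetal, a known TiCl4-mediated route to salicylates, 3-hydroxyhomophthalates and ortho-acylphenols. TiCl4 ionises the acetal of 8 to an oxocarbenium ion, which is attacked by the unhindered terminal CH2 of 7 (Mukaiyama-type alkylation) to give 9. The remaining silyl enol ether carbon of 9 then adds to the titanium-activated ketone in a 6-(enolendo)-exo-trig aldol closure, and loss of water and methanol from the resulting cyclohexenone aromatises ring B. No stereocentre is created: the methoxy-bearing carbon of 9 is racemic and becomes an aromatic CH. Two selectivities are needed. First, the terminal carbon must bond to the acetal carbon and the central carbon to the ketone; the much higher electrophilicity of the oxocarbenium ion over the chelated keto ester carbonyl should secure this and place CH2CO2Me next to the aroyl group. Second, the ring must close from the silyl enol ether carbon onto the keto ester ketone and not from the keto ester methylene onto the diketone carbonyl; the silyl enol ether is the only preformed nucleophile in 9, and the competing carbonyl is deactivated as a vinylogous silyl ester. The aroyl carbon enters already bonded to ring A, so no bond is formed at the hindered ketone.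

Step 6
Reactants: 10 methyl 2-[2-(2-ethyl-4,6-dimethoxybenzoyl)-3-hydroxyphenyl]acetate
Product: 11 methyl 2-[2-(2-ethyl-4,6-dimethoxybenzoyl)-3-methoxyphenyl]acetate
Conditions: MeI, K2CO3, DMF, 20 °C
Reagents that add atoms: iodomethane, CI
Why: Williamson ether synthesis on the phenoxide; carbonate is too weak to deprotonate the arylacetate CH2, and at room temperature the phenoxide should not displace the ring A ortho methoxy group to form a xanthone.

Step 7
Reactants: 11 methyl 2-[2-(2-ethyl-4,6-dimethoxybenzoyl)-3-methoxyphenyl]acetate
Product: 12 2-[2-(2-ethyl-4,6-dimethoxybenzoyl)-3-methoxyphenyl]acetic acid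
Conditions: LiOH, THF–H2O, 20 °C; then aq. HCl
Reagents that add atoms: lithium hydroxide, [Li+].[OH-]
Why: Saponification of an unhindered methyl ester; the aryl methyl ethers and the shielded diaryl ketone are inert to aqueous hydroxide at room temperature.

Step 8
Reactants: 12 2-[2-(2-ethyl-4,6-dimethoxybenzoyl)-3-methoxyphenyl]acetic acid, 13 2,2,6-trimethyl-4H-1,3-dioxin-4-one
Product: 16 6-{3-[2-(2-ethyl-4,6-dimethoxybenzoyl)-3-methoxyphenyl]-2-oxopropyl}-2,2-dimethyl-4H-1,3-dioxin-4-one, via acyl imidazolide 14 (not isolated), via lithium dienolate 15 (not isolated)
Conditions: 12, CDI, THF, 20 °C; then added to 13 and LiN(SiMe3)2 (2.4 equiv each), THF, −78 → −30 °C; aq. NH4Cl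
Reagents that add atoms: none
Why: Claisen-type C-acylation of the dioxinone dienolate at its exocyclic carbon by an acyl imidazolide, a known entry to β-keto dioxinones. The second equivalent of 15 deprotonates the product, and the diaryl ketone is too shielded to compete as an electrophile at low temperature.

Step 9
Reactants: 16 6-{3-[2-(2-ethyl-4,6-dimethoxybenzoyl)-3-methoxyphenyl]-2-oxopropyl}-2,2-dimethyl-4H-1,3-dioxin-4-one
Product: 18 6-{[2-(2-ethyl-4,6-dimethoxybenzoyl)-3-methoxyphenyl]methyl}-4-hydroxy-2H-pyran-2-one, via acylketene 17 (not isolated)
Conditions: toluene, 110 °C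
Reagents that add atoms: none
Why: Thermal retro-hetero-Diels–Alder loss of acetone gives acylketene 17, whose δ-ketone enol oxygen adds to the ketene carbon to close the 4-hydroxy-2-pyrone, a known fate of β-keto dioxinones heated without a nucleophile. The medium is neutral, so no enolate is present to attack the diaryl ketone.

Step 10
Reactants: 18 6-{[2-(2-ethyl-4,6-dimethoxybenzoyl)-3-methoxyphenyl]methyl}-4-hydroxy-2H-pyran-2-one
Product: 19 6-{[2-(2-ethyl-4,6-dihydroxybenzoyl)-3-hydroxyphenyl]methyl}-4-hydroxy-2H-pyran-2-one
Conditions: BBr3 (excess), CH2Cl2, −78 → 20 °C; then MeOH, H2O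
Reagents that add atoms: none
Why: Lewis-acid cleavage of aryl methyl ethers (boron coordination, then bromide attack on methyl). The two ethers ortho to the ketone should fall quickly through six-membered boron chelates and the para ether with excess reagent at 20 °C, while the pyrone and the diaryl ketone are inert to BBr3.

## Compound list

1 | 1-ethyl-3,5-dimethoxybenzene | CCc1cc(OC)cc(OC)c1 | starting material
2 | 1-(2-ethyl-4,6-dimethoxyphenyl)ethan-1-one | CCc1cc(OC)cc(OC)c1C(C)=O | intermediate
3 | ethyl acetate | CCOC(C)=O | starting material
4 | 1-(2-ethyl-4,6-dimethoxyphenyl)butane-1,3-dione | CCc1cc(OC)cc(OC)c1C(=O)CC(C)=O | intermediate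
5 | (Z)-1-(2-ethyl-4,6-dimethoxyphenyl)-3-(trimethylsilyloxy)but-2-en-1-one | CCc1cc(OC)cc(OC)c1C(=O)/C=C(/C)O[Si](C)(C)C | intermediate
6 | lithium (1Z)-1-(2-ethyl-4,6-dimethoxyphenyl)-3-(trimethylsilyloxy)buta-1,3-dien-1-olate | CCc1cc(OC)cc(OC)c1/C([O-])=C/C(=C)O[Si](C)(C)C.[Li+] | intermediate
7 | (Z)-1-(2-ethyl-4,6-dimethoxyphenyl)-1,3-bis(trimethylsilyloxy)buta-1,3-diene | CCc1cc(OC)cc(OC)c1/C(O[Si](C)(C)C)=C/C(=C)O[Si](C)(C)C | intermediate
8 | methyl 5,5-dimethoxy-3-oxopentanoate | COC(OC)CC(=O)CC(=O)OC | starting material
9 | methyl (8Z)-9-(2-ethyl-4,6-dimethoxyphenyl)-5-methoxy-3,7-dioxo-9-(trimethylsilyloxy)non-8-enoate, racemic at C5 | CCc1cc(OC)cc(OC)c1/C(O[Si](C)(C)C)=C/C(=O)CC(OC)CC(=O)CC(=O)OC | intermediate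
10 | methyl 2-[2-(2-ethyl-4,6-dimethoxybenzoyl)-3-hydroxyphenyl]acetate | CCc1cc(OC)cc(OC)c1C(=O)c1c(O)cccc1CC(=O)OC | intermediate
11 | methyl 2-[2-(2-ethyl-4,6-dimethoxybenzoyl)-3-methoxyphenyl]acetate | CCc1cc(OC)cc(OC)c1C(=O)c1c(OC)cccc1CC(=O)OC | intermediate
12 | 2-[2-(2-ethyl-4,6-dimethoxybenzoyl)-3-methoxyphenyl]acetic acid | CCc1cc(OC)cc(OC)c1C(=O)c1c(OC)cccc1CC(=O)O | intermediate
13 | 2,2,6-trimethyl-4H-1,3-dioxin-4-one | CC1=CC(=O)OC(C)(C)O1 | starting material
14 | 2-[2-(2-ethyl-4,6-dimethoxybenzoyl)-3-methoxyphenyl]-1-(1H-imidazol-1-yl)ethan-1-one | CCc1cc(OC)cc(OC)c1C(=O)c1c(OC)cccc1CC(=O)n1ccnc1 | intermediate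
15 | lithium 2,2-dimethyl-6-methylidene-6H-1,3-dioxin-4-olate | C=C1C=C([O-])OC(C)(C)O1.[Li+] | intermediate
16 | 6-{3-[2-(2-ethyl-4,6-dimethoxybenzoyl)-3-methoxyphenyl]-2-oxopropyl}-2,2-dimethyl-4H-1,3-dioxin-4-one | CCc1cc(OC)cc(OC)c1C(=O)c1c(OC)cccc1CC(=O)CC1=CC(=O)OC(C)(C)O1 | intermediate
17 | 6-[2-(2-ethyl-4,6-dimethoxybenzoyl)-3-methoxyphenyl]hex-1-ene-1,3,5-trione | CCc1cc(OC)cc(OC)c1C(=O)c1c(OC)cccc1CC(=O)CC(=O)C=C=O | intermediate
18 | 6-{[2-(2-ethyl-4,6-dimethoxybenzoyl)-3-methoxyphenyl]methyl}-4-hydroxy-2H-pyran-2-one | CCc1cc(OC)cc(OC)c1C(=O)c1c(OC)cccc1Cc1cc(O)cc(=O)o1 | intermediate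
19 | 6-{[2-(2-ethyl-4,6-dihydroxybenzoyl)-3-hydroxyphenyl]methyl}-4-hydroxy-2H-pyran-2-one | CCc1cc(O)cc(O)c1C(=O)c1c(O)cccc1Cc1cc(O)cc(=O)o1 | target

## Step count and least certain steps

Total steps: 10. Longest linear sequence: 10 steps (1 to 19); compounds 3, 8 and 13 are bought.

**Step 5 (key step).** The ring closure may run in the wrong sense: once the silyl group is lost, the active methylene of the keto ester arm can attack the diketone carbonyl and give the isomeric salicylate. HCl set free when TiCl4 enolises the β-keto ester may also protodesilylate the diene and return 4. A third risk is first attack at the ketone instead of the acetal.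

Fallback, from 7 back to 12: the same TiCl4 condensation is run on 7 with commercial 4,4-dimethoxybutan-2-one, a partner with no second active methylene. This should give (2-ethyl-4,6-dimethoxyphenyl)(2-hydroxy-6-methylphenyl)methanone F1. O-Methylation (MeI, K2CO3, DMF) gives (2-ethyl-4,6-dimethoxyphenyl)(2-methoxy-6-methylphenyl)methanone F2. Lateral deprotonation of the ortho methyl group (LiN(i-Pr)2, THF, −78 °C) and carboxylation of the dienolate with CO2 then give acid 12. The methyl group should be deprotonated in preference to the secondary, more hindered benzylic CH2 of the ring A ethyl group.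

**Step 8.** Proton transfer from the doubly activated benzylic CH2 of 14 to dienolate 15 may outrun C-acylation. The consequences would be ketene formation, self-condensation, or cyclisation of the enolate through the neighbouring ketone oxygen, with acid recovered on work-up.

Fallback, from 11 back to 18: ester 11, which is less acidic and has a poorer leaving group, is acylated onto the dianion of methyl acetoacetate (NaH, then n-BuLi, THF, 0 °C, excess dianion). This gives methyl 6-[2-(2-ethyl-4,6-dimethoxybenzoyl)-3-methoxyphenyl]-3,5-dioxohexanoate F3. Lactonisation with DBU in toluene then closes pyrone 18. This bypasses 12 and 16 and saves one step, at the cost of a base-mediated ring closure.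

**Step 10.** After the two chelated ortho ethers have gone, the boron chelate deactivates ring A. Cleavage of the para methoxy group may then stall, while the electron-rich product slowly degrades on long exposure to BBr3 and HBr.

Fallback, from 18 back to 19: the deprotection is split. BCl3 (CH2Cl2, −78 → 0 °C) removes only the two chelation-activated ortho methyl groups and gives 6-{[2-(2-ethyl-6-hydroxy-4-methoxybenzoyl)-3-hydroxyphenyl]methyl}-4-hydroxy-2H-pyran-2-one F4. The isolated para ether is then cleaved by the hard-acid, soft-nucleophile pair AlCl3 and ethanethiol (CH2Cl2, 0 → 20 °C) to give 19.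

**Step 1.** Some acylation may occur between the two methoxy groups, and AlCl3 may cleave the methyl ether ortho to the new ketone.

Fallback, from 1 back to 2: bromination with N-bromosuccinimide (MeCN, 0 °C) goes para to a methoxy group and gives 2-bromo-1-ethyl-3,5-dimethoxybenzene F5. Bromine–lithium exchange (n-BuLi, THF, −78 °C) and acylation of the aryllithium with N-methoxy-N-methylacetamide then give 2 with the position fixed by the halogen.

## Further compounds

F1 | step 5 | (2-ethyl-4,6-dimethoxyphenyl)(2-hydroxy-6-methylphenyl)methanone | CCc1cc(OC)cc(OC)c1C(=O)c1c(O)cccc1C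
F2 | step 5 | (2-ethyl-4,6-dimethoxyphenyl)(2-methoxy-6-methylphenyl)methanone | CCc1cc(OC)cc(OC)c1C(=O)c1c(OC)cccc1C
F3 | step 8 | methyl 6-[2-(2-ethyl-4,6-dimethoxybenzoyl)-3-methoxyphenyl]-3,5-dioxohexanoate | CCc1cc(OC)cc(OC)c1C(=O)c1c(OC)cccc1CC(=O)CC(=O)CC(=O)OC
F4 | step 10 | 6-{[2-(2-ethyl-6-hydroxy-4-methoxybenzoyl)-3-hydroxyphenyl]methyl}-4-hydroxy-2H-pyran-2-one | CCc1cc(OC)cc(O)c1C(=O)c1c(O)cccc1Cc1cc(O)cc(=O)o1
F5 | step 1 | 2-bromo-1-ethyl-3,5-dimethoxybenzene | CCc1cc(OC)cc(OC)c1Br
A1 | alternative 1 | 5-(tert-butyldimethylsilyloxy)-1-(2-ethyl-4,6-dimethoxyphenyl)pent-2-yn-1-one | CCc1cc(OC)cc(OC)c1C(=O)C#CCCO[Si](C)(C)C(C)(C)C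
A2 | alternative 1 | 1-methoxycyclohexa-1,3-diene | COC1=CC=CCC1
A3 | alternative 1 | {2-[2-(tert-butyldimethylsilyloxy)ethyl]-6-methoxyphenyl}(2-ethyl-4,6-dimethoxyphenyl)methanone | CCc1cc(OC)cc(OC)c1C(=O)c1c(OC)cccc1CCO[Si](C)(C)C(C)(C)C
A4 | alternative 2 | methyl 3-{2-[2-(tert-butyldimethylsilyloxy)ethyl]-6-methoxyphenyl}-3-oxopropanoate | COC(=O)CC(=O)c1c(OC)cccc1CCO[Si](C)(C)C(C)(C)C
A5 | alternative 2 | (E)-hex-3-en-2-one | CC/C=C/C(C)=O
A6 | alternative 2 | racemic trans-4-{2-[2-(tert-butyldimethylsilyloxy)ethyl]-6-methoxybenzoyl}-5-ethylcyclohexane-1,3-dione (one enantiomer drawn) | CC[C@@H]1CC(=O)CC(=O)[C@H]1C(=O)c1c(OC)cccc1CCO[Si](C)(C)C(C)(C)C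
A7 | alternative 3 | 3-methoxy-2-(trimethylsilyl)phenyl trifluoromethanesulfonate | COc1cccc(OS(=O)(=O)C(F)(F)F)c1[Si](C)(C)C
A8 | alternative 3 | methyl 3-(2-ethyl-4,6-dimethoxyphenyl)-3-oxopropanoate | CCc1cc(OC)cc(OC)c1C(=O)CC(=O)OC
A9 | alternative 3 | methyl 2-[2-(2-ethyl-4,6-dimethoxybenzoyl)-3-methoxyphenyl]acetate | CCc1cc(OC)cc(OC)c1C(=O)c1c(OC)cccc1CC(=O)OC
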